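**Strategy.** The bicyclo[3.3.1]nonane is cut at C1–C8, the bond joining a bridgehead to the quaternary centre C8 (methyl, 4-methylpent-3-enyl). C6–C7–C8 is read as C1–C3 of geraniol and the oxygenated ring C9–C1–C2–C3–C4–C5 as a Cs-symmetric 1,5-dimethoxycyclohexa-1,4-diene. A Lewis-acid-triggered opening of the (2R,3R)-epoxide by one of the two diastereotopic enol ethers closes ring C1–C8–C7–C6–C5–C9, sets C8 by inversion, fixes the quaternary bridgehead C5 and C1 by desymmetrisation and leaves an oxygen at C7, later turned into the endo prenyl group. The precursor is an achiral diene alkylated with epoxygeranyl bromide; its only stereocentres are those of the epoxide.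

Key step: step 5

Remarks on the chemistry:
- Ring atoms are numbered as in the target: C1 and C5 bridgeheads, C2–C3–C4 the β-diketone bridge, C6–C7–C8 the carbon bridge, C9 the one-carbon ketone bridge.
- "Exo" at C7 means pointing away from the C2–C4 bridge, "endo" toward it. Prenyl = 3-methylbut-2-en-1-yl.
- The target SMILES (one enol tautomer) corresponds to 8-methyl axial, 8-homoprenyl equatorial and 7-prenyl endo; its descriptors are (1S,5S,7S,8S).
- Assumption: 3-acetoxybenzoyl chloride (20) is taken as a catalogue compound.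

Step 1
Reactants: 1 geraniol
Product: 2 (2R,3R)-2,3-epoxygeraniol
Conditions: Ti(OiPr)4 (cat.), D-(−)-diethyl tartrate (cat.), t-BuOOH, 4 Å MS, CH2Cl2, −20 °C
Reagents that add atoms: tert-butyl hydroperoxide CC(C)(C)OO
Why: Sharpless asymmetric epoxidation is selective for the allylic-alcohol double bond and, with the D-(−)-tartrate ligand, should deliver oxygen to the face that gives the (2R,3R)-epoxide, which fixes the future C7 and C8.

Step 2
Reactants: 2 (2R,3R)-2,3-epoxygeraniol
Product: 4 (2S,3R)-2-(bromomethyl)-3-methyl-3-(4-methylpent-3-en-1-yl)oxirane, via epoxygeranyl mesylate 3 (not isolated)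
Conditions: MsCl, Et3N, CH2Cl2, −20 °C; then LiBr, THF, 0 °C to rt
Reagents that add atoms: lithium bromide [Li+].[Br-]
Why: Sulfonylation and Finkelstein-type SN2 displacement at the primary carbon should leave the trisubstituted epoxide and both stereocentres untouched (the C2 descriptor changes only through CIP priorities).

Step 3
Reactants: 5 1,5-dimethoxycyclohexa-1,4-diene
Product: 7 1,5-dimethoxy-6-(3-methylbut-2-en-1-yl)cyclohexa-1,4-diene, via 6-lithio-1,5-dimethoxycyclohexa-1,4-diene 6 (not isolated)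
Conditions: t-BuLi, THF, −78 °C; then prenyl bromide, −78 to 0 °C
Reagents that add atoms: prenyl bromide CC(C)=CCBr
Why: Deprotonation of the bis-allylic CH2 flanked by the two methoxy-bearing carbons gives a pentadienyl lithium that is alkylated at its central carbon by SN2 (alkylation of a Birch-type diene), with no stereocentre formed.

Step 4
Reactants: 7 1,5-dimethoxy-6-(3-methylbut-2-en-1-yl)cyclohexa-1,4-diene; 4 (2S,3R)-2-(bromomethyl)-3-methyl-3-(4-methylpent-3-en-1-yl)oxirane
Product: 9 1,5-dimethoxy-6-(3-methylbut-2-en-1-yl)-6-{[(2R,3R)-3-methyl-3-(4-methylpent-3-en-1-yl)oxiran-2-yl]methyl}cyclohexa-1,4-diene, via 6-lithio-6-prenyl diene 8 (not isolated)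
Conditions: t-BuLi, THF, −78 °C; then 4, −78 to −30 °C
Reagents that add atoms: none
Why: A second deprotonation at the same carbon and SN2 alkylation by the primary bromide should build the quaternary carbon (future C5), not yet stereogenic because its two enol-ether arms are constitutionally identical; the epoxide is introduced last so that no carbanion is generated next to it.

Step 5
Reactants: 9 1,5-dimethoxy-6-(3-methylbut-2-en-1-yl)-6-{[(2R,3R)-3-methyl-3-(4-methylpent-3-en-1-yl)oxiran-2-yl]methyl}cyclohexa-1,4-diene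
Product: 11 7,9-epoxy-4,9-dimethoxy-8-methyl-5-(3-methylbut-2-en-1-yl)-8-(4-methylpent-3-en-1-yl)bicyclo[3.3.1]non-3-ene, via O-silyl oxocarbenium triflate 10 (not isolated)
Conditions: TMSOTf, 2,6-lutidine, CH2Cl2, −78 °C
Reagents that add atoms: none
Why: Silylation of the epoxide oxygen makes the tertiary carbon C8 electrophilic, the β-carbon (C1) of one methyl enol ether attacks it anti to the breaking C8–O bond, and the resulting C9 methoxy-oxocarbenium ion is captured by the C7 silyl ether oxygen with loss of the silyl group to give the bridged mixed ketal. The closest known reaction type is the Lewis-acid epoxide-initiated cation–olefin (polyene-type) cyclization terminated by an enol ether. The carbocycle C1–C8–C7–C6–C5–C9 closes in the 6-endo mode at the epoxide (attack at the distal, more substituted carbon; enol-endo for the nucleophile), and the C7–O–C9 bridge closes by 5-exo-trig addition to the oxocarbenium ion. C8 is set by stereospecific inversion at the epoxide carbon, C7 is carried over from the epoxide, C1 and C5 are set together by the choice of one of the two diastereotopic enol ethers, and C9 is dictated by the bridge. The step needs attack at the tertiary and not the secondary epoxide carbon (secured by the cation-stabilising substitution at C8), selection of one enol ether (only one arm reaches the backside of C8 through a chair-like transition state with the homoprenyl chain pseudo-equatorial and the C7 oxygen placed to bridge to C9), and reaction of the enol ether ahead of the prenyl and homoprenyl double bonds (secured by its much higher nucleophilicity). 2,6-Lutidine buffers triflic acid so that the second enol ether survives.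

Step 6
Reactants: 11 7,9-epoxy-4,9-dimethoxy-8-methyl-5-(3-methylbut-2-en-1-yl)-8-(4-methylpent-3-en-1-yl)bicyclo[3.3.1]non-3-ene
Product: 12 7,9-epoxy-4,9-dimethoxy-8-methyl-5-(3-methylbut-2-en-1-yl)-8-(4-methylpent-3-en-1-yl)bicyclo[3.3.1]non-3-en-2-one
Conditions: t-BuOOH (decane), PhI(OAc)2, K2CO3 (cat.), EtOAc, −20 °C
Reagents that add atoms: tert-butyl hydroperoxide CC(C)(C)OO
Why: The C2 methylene is the only C–H allylic to an electron-rich enol ether, so hydrogen abstraction by the tert-butylperoxyl radical, recombination and Kornblum–DeLaMare-type collapse of the mixed peroxide (radical allylic oxidation) should give the vinylogous ester carbonyl selectively, with no stereocentre created.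

Step 7
Reactants: 12 7,9-epoxy-4,9-dimethoxy-8-methyl-5-(3-methylbut-2-en-1-yl)-8-(4-methylpent-3-en-1-yl)bicyclo[3.3.1]non-3-en-2-one
Product: 13 7-exo-hydroxy-4-methoxy-8-methyl-5-(3-methylbut-2-en-1-yl)-8-(4-methylpent-3-en-1-yl)bicyclo[3.3.1]non-3-ene-2,9-dione
Conditions: TsOH·H2O (cat.), acetone/H2O, rt
Reagents that add atoms: water O
Why: Acid-catalysed ketal hydrolysis should open the strained 7-oxabicyclo[2.2.1]heptane mixed ketal much faster than the hindered vinylogous ester is hydrolysed, releasing the C9 ketone and the C7 exo alcohol with no change at any stereocentre.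

Step 8
Reactants: 13 7-exo-hydroxy-4-methoxy-8-methyl-5-(3-methylbut-2-en-1-yl)-8-(4-methylpent-3-en-1-yl)bicyclo[3.3.1]non-3-ene-2,9-dione
Product: 15 7-exo-hydroxy-4-methoxy-8-methyl-1,5-bis(3-methylbut-2-en-1-yl)-8-(4-methylpent-3-en-1-yl)bicyclo[3.3.1]non-3-ene-2,9-dione, via O7-C1-dilithio species 14 (not isolated)
Conditions: LDA (2.1 equiv), THF, −78 to −40 °C; then prenyl bromide, −78 to −20 °C; H2O
Reagents that add atoms: prenyl bromide CC(C)=CCBr
Why: After the hydroxyl proton, LDA should remove the bridgehead C1–H flanked by the C2 and C9 carbonyl groups, and the bridgehead carbanion is alkylated with the retention a bridgehead enforces, while the lithium alkoxide stays a spectator as in Fráter–Seebach dianion alkylations.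

Step 9
Reactants: 15 7-exo-hydroxy-4-methoxy-8-methyl-1,5-bis(3-methylbut-2-en-1-yl)-8-(4-methylpent-3-en-1-yl)bicyclo[3.3.1]non-3-ene-2,9-dione
Product: 16 4-methoxy-8-methyl-1,5-bis(3-methylbut-2-en-1-yl)-8-(4-methylpent-3-en-1-yl)bicyclo[3.3.1]non-3-ene-2,7,9-trione
Conditions: TPAP (cat.), NMO, 4 Å MS, CH2Cl2, rt
Reagents that add atoms: none
Why: Ley–Griffith oxidation should convert the secondary C7 alcohol into the ketone under neutral conditions that spare the trisubstituted alkenes and the non-enolisable β-diketone unit, removing the C7 stereocentre on purpose.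

Step 10
Reactants: 16 4-methoxy-8-methyl-1,5-bis(3-methylbut-2-en-1-yl)-8-(4-methylpent-3-en-1-yl)bicyclo[3.3.1]non-3-ene-2,7,9-trione
Product: 17 4-methoxy-8-methyl-7-methylidene-1,5-bis(3-methylbut-2-en-1-yl)-8-(4-methylpent-3-en-1-yl)bicyclo[3.3.1]non-3-ene-2,9-dione
Conditions: Ph3PCH3Br, KHMDS, THF/toluene, 0 to 60 °C
Reagents that add atoms: methyltriphenylphosphonium bromide C[P+](c1ccccc1)(c1ccccc1)c1ccccc1.[Br-]
Why: Wittig methylenation should occur only at the C7 ketone, because the C9 ketone now lies between two quaternary carbons and the C2 carbonyl is a vinylogous ester.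

Step 11
Reactants: 17 4-methoxy-8-methyl-7-methylidene-1,5-bis(3-methylbut-2-en-1-yl)-8-(4-methylpent-3-en-1-yl)bicyclo[3.3.1]non-3-ene-2,9-dione
Product: 19 4-methoxy-8-methyl-1,5,7-tris(3-methylbut-2-en-1-yl)-8-(4-methylpent-3-en-1-yl)bicyclo[3.3.1]non-3-ene-2,9-dione (7-endo prenyl), via B-alkyl-9-BBN adduct 18 (not isolated)
Conditions: 9-BBN, THF, rt; then Me2C=CHBr, PdCl2(dppf) (cat.), AsPh3 (cat.), K3PO4, DMF/H2O, 50 °C
Reagents that add atoms: 1-bromo-2-methylprop-1-ene CC(C)=CBr
Why: 9-BBN should hydroborate the 1,1-disubstituted alkene far faster than the trisubstituted alkenes or the hindered carbonyl groups, placing boron on the terminal carbon and hydrogen on C7 from the exo face (the endo face is blocked by the C2–C4 bridge), so that the CH2B arm and, after B-alkyl Suzuki–Miyaura coupling, the prenyl group are endo.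

Step 12
Reactants: 19 4-methoxy-8-methyl-1,5,7-tris(3-methylbut-2-en-1-yl)-8-(4-methylpent-3-en-1-yl)bicyclo[3.3.1]non-3-ene-2,9-dione; 20 3-acetoxybenzoyl chloride
Product: 22 3-(3-acetoxybenzoyl)-4-methoxy-8-methyl-1,5,7-tris(3-methylbut-2-en-1-yl)-8-(4-methylpent-3-en-1-yl)bicyclo[3.3.1]non-3-ene-2,9-dione, via 3-lithio derivative 21 (not isolated)
Conditions: LiTMP, THF, −78 °C; then 20, −78 to −40 °C
Reagents that add atoms: none
Why: With both bridgeheads quaternary the only acidic C–H is the vinylic C3–H between the carbonyl and the methoxy-bearing carbon, so LiTMP should give the C3 vinyllithium, which is acylated by the acid chloride (directed lithiation–acylation) faster than it attacks the aryl acetate.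

Step 13
Reactants: 22 3-(3-acetoxybenzoyl)-4-methoxy-8-methyl-1,5,7-tris(3-methylbut-2-en-1-yl)-8-(4-methylpent-3-en-1-yl)bicyclo[3.3.1]non-3-ene-2,9-dione
Product: 23 CNP0406274.1
Conditions: LiOH, dioxane/H2O, 90 °C; then 1 M HCl to pH 3
Reagents that add atoms: lithium hydroxide [Li+].[OH-]
Why: Hydroxide should cleave the vinylogous methyl ester by addition–elimination at C4 and saponify the aryl acetate, and the delocalised triketone enolate resists retro-Claisen cleavage until acidification releases the target with all four stereocentres untouched.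

**Compound list**

1 | geraniol, (2E)-3,7-dimethylocta-2,6-dien-1-ol | CC(C)=CCC/C(C)=C/CO | starting material
2 | (2R,3R)-2,3-epoxygeraniol | OC[C@H]1O[C@]1(C)CCC=C(C)C | intermediate
3 | (2R,3R)-2,3-epoxygeranyl methanesulfonate | CS(=O)(=O)OC[C@H]1O[C@]1(C)CCC=C(C)C | intermediate
4 | (2S,3R)-2-(bromomethyl)-3-methyl-3-(4-methylpent-3-en-1-yl)oxirane (epoxygeranyl bromide) | BrC[C@H]1O[C@]1(C)CCC=C(C)C | intermediate
5 | 1,5-dimethoxycyclohexa-1,4-diene | COC1=CCC=C(OC)C1 | starting material
6 | 6-lithio-1,5-dimethoxycyclohexa-1,4-diene | COC1=CCC=C(OC)C1[Li] | intermediate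
7 | 1,5-dimethoxy-6-(3-methylbut-2-en-1-yl)cyclohexa-1,4-diene | COC1=CCC=C(OC)C1CC=C(C)C | intermediate
8 | 6-lithio-1,5-dimethoxy-6-(3-methylbut-2-en-1-yl)cyclohexa-1,4-diene | COC1=CCC=C(OC)C1([Li])CC=C(C)C | intermediate
9 | 1,5-dimethoxy-6-prenyl-6-{[(2R,3R)-3-methyl-3-(4-methylpent-3-en-1-yl)oxiran-2-yl]methyl}cyclohexa-1,4-diene | COC1=CCC=C(OC)C1(CC=C(C)C)C[C@H]2O[C@]2(C)CCC=C(C)C | intermediate
10 | ring-closed C9 methoxy-oxocarbenium triflate with C7 OSiMe3 | CC(C)=CCC[C@@]1(C)[C@H](O[Si](C)(C)C)C[C@]2(CC=C(C)C)C(=[O+]C)[C@H]1CC=C2OC.[O-]S(=O)(=O)C(F)(F)F | intermediate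
11 | bridged ketal, 7,9-epoxy-4,9-dimethoxy-8-methyl-5-prenyl-8-(4-methylpent-3-en-1-yl)bicyclo[3.3.1]non-3-ene (8-methyl axial, oxygen exo at C7) | CC(C)=CCC[C@@]1(C)[C@H]2C[C@@]3(CC=C(C)C)C(OC)=CC[C@@H]1[C@@]3(OC)O2 | intermediate
12 | the 3-en-2-one of 11 | CC(C)=CCC[C@@]1(C)[C@H]2C[C@@]3(CC=C(C)C)C(OC)=CC(=O)[C@@H]1[C@@]3(OC)O2 | intermediate
13 | 7-exo-hydroxy-4-methoxy-8-methyl-5-prenyl-8-(4-methylpent-3-en-1-yl)bicyclo[3.3.1]non-3-ene-2,9-dione | CC(C)=CCC[C@@]1(C)[C@H](O)C[C@]2(CC=C(C)C)C(=O)[C@H]1C(=O)C=C2OC | intermediate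
14 | O7,C1-dilithio derivative of 13 | CC(C)=CCC[C@@]1(C)[C@H](O[Li])C[C@]2(CC=C(C)C)C(=O)[C@@]1([Li])C(=O)C=C2OC | intermediate
15 | 7-exo-hydroxy-4-methoxy-8-methyl-1,5-diprenyl-8-(4-methylpent-3-en-1-yl)bicyclo[3.3.1]non-3-ene-2,9-dione | CC(C)=CCC[C@@]1(C)[C@H](O)C[C@]2(CC=C(C)C)C(=O)[C@@]1(CC=C(C)C)C(=O)C=C2OC | intermediate
16 | 4-methoxy-8-methyl-1,5-diprenyl-8-(4-methylpent-3-en-1-yl)bicyclo[3.3.1]non-3-ene-2,7,9-trione | CC(C)=CCC[C@@]1(C)C(=O)C[C@]2(CC=C(C)C)C(=O)[C@@]1(CC=C(C)C)C(=O)C=C2OC | intermediate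
17 | 4-methoxy-8-methyl-7-methylidene-1,5-diprenyl-8-(4-methylpent-3-en-1-yl)bicyclo[3.3.1]non-3-ene-2,9-dione | CC(C)=CCC[C@@]1(C)C(=C)C[C@]2(CC=C(C)C)C(=O)[C@@]1(CC=C(C)C)C(=O)C=C2OC | intermediate
18 | 7-endo-[(9-borabicyclo[3.3.1]nonan-9-yl)methyl] adduct of 17 | CC(C)=CCC[C@@]1(C)[C@@H](CB3C4CCCC3CCC4)C[C@]2(CC=C(C)C)C(=O)[C@@]1(CC=C(C)C)C(=O)C=C2OC | intermediate
19 | 4-methoxy-8-methyl-1,5,7-triprenyl-8-(4-methylpent-3-en-1-yl)bicyclo[3.3.1]non-3-ene-2,9-dione (7-endo prenyl) | CC(C)=CCC[C@@]1(C)[C@@H](CC=C(C)C)C[C@]2(CC=C(C)C)C(=O)[C@@]1(CC=C(C)C)C(=O)C=C2OC | intermediate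
20 | 3-acetoxybenzoyl chloride | CC(=O)Oc1cccc(C(=O)Cl)c1 | starting material
21 | 3-lithio derivative of 19 | CC(C)=CCC[C@@]1(C)[C@@H](CC=C(C)C)C[C@]2(CC=C(C)C)C(=O)[C@@]1(CC=C(C)C)C(=O)C([Li])=C2OC | intermediate
22 | 3-(3-acetoxybenzoyl)-4-methoxy-8-methyl-1,5,7-triprenyl-8-(4-methylpent-3-en-1-yl)bicyclo[3.3.1]non-3-ene-2,9-dione | CC(C)=CCC[C@@]1(C)[C@@H](CC=C(C)C)C[C@]2(CC=C(C)C)C(=O)[C@@]1(CC=C(C)C)C(=O)C(C(=O)c1cccc(OC(C)=O)c1)=C2OC | intermediate
23 | CNP0406274.1, (1S,5S,7S,8S)-4-hydroxy-3-(3-hydroxybenzoyl)-8-methyl-1,5,7-tris(3-methylbut-2-en-1-yl)-8-(4-methylpent-3-en-1-yl)bicyclo[3.3.1]non-3-ene-2,9-dione (tautomer as drawn) | CC(C)=CCC[C@@]1(C)[C@@H](CC=C(C)C)C[C@]2(CC=C(C)C)C(=O)[C@@]1(CC=C(C)C)C(=O)C(C(=O)c1cccc(O)c1)=C2O | target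

**Step count.** Total: 13 steps. Longest linear sequence: 12 steps (steps 1, 2 and 4–13, from geraniol).

**Steps most likely to fail.** The key step 5 is ranked below the three that follow, because its reaction type is established for this substrate class and its specific demand (selection of one enol ether) is covered in its Why line.

Step 11. The congested B-alkyl borane may transmetalate to palladium so slowly that protodeboronation outruns cross-coupling. The fallback sets out from 18: oxidation (NaBO3·4H2O) should give the 7-endo hydroxymethyl compound F1, and I2, PPh3 and imidazole convert it into the 7-endo iodomethyl compound F2. SN2 coupling of F2 with lithium bis(2-methylprop-1-enyl)cuprate, which should not add to the hindered C9 ketone or the vinylogous ester, comes back to the route at 19. The C–C bond is then made by copper-mediated sp3–sp2 substitution instead of palladium catalysis.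

Step 8. The second metalation of the lithium alkoxide may stay incomplete, or the alkoxide may be O-prenylated, which erodes the bridgehead alkylation. The fallback sets out from 13: TESCl and imidazole give the C7 triethylsilyl ether F3, LDA gives its bridgehead lithio derivative F4, and prenyl bromide gives the C1-prenylated silyl ether F5. TBAF buffered with AcOH removes the silyl group and comes back to the route at 15. The alkylation is then run on the monoanion of a protected substrate instead of on a dianion.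

Step 10. The basic ylide may enolise the neopentyl-type C7 ketone instead of adding to it, so that conversion stalls. The fallback sets out from 16: the weakly basic organocerium reagent from Me3SiCH2Li and CeCl3 should add to the C7 carbonyl from the exo face to give the β-hydroxysilane F6. Peterson elimination (KH, THF) comes back to the route at 17. The alkene is then made by addition–elimination and not by a phosphorus ylide.

Further compounds
F1 | step 11 | 7-endo-(hydroxymethyl)-4-methoxy-8-methyl-1,5-diprenyl-8-(4-methylpent-3-en-1-yl)bicyclo[3.3.1]non-3-ene-2,9-dione | CC(C)=CCC[C@@]1(C)[C@@H](CO)C[C@]2(CC=C(C)C)C(=O)[C@@]1(CC=C(C)C)C(=O)C=C2OC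
F2 | step 11 | 7-endo-(iodomethyl)-4-methoxy-8-methyl-1,5-diprenyl-8-(4-methylpent-3-en-1-yl)bicyclo[3.3.1]non-3-ene-2,9-dione | CC(C)=CCC[C@@]1(C)[C@@H](CI)C[C@]2(CC=C(C)C)C(=O)[C@@]1(CC=C(C)C)C(=O)C=C2OC
F3 | step 8 | C7 triethylsilyl ether of 13 | CC(C)=CCC[C@@]1(C)[C@H](O[Si](CC)(CC)CC)C[C@]2(CC=C(C)C)C(=O)[C@H]1C(=O)C=C2OC
F4 | step 8 | bridgehead (C1) lithio derivative of F3 | CC(C)=CCC[C@@]1(C)[C@H](O[Si](CC)(CC)CC)C[C@]2(CC=C(C)C)C(=O)[C@@]1([Li])C(=O)C=C2OC
F5 | step 8 | C7 triethylsilyl ether of 15 | CC(C)=CCC[C@@]1(C)[C@H](O[Si](CC)(CC)CC)C[C@]2(CC=C(C)C)C(=O)[C@@]1(CC=C(C)C)C(=O)C=C2OC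
F6 | step 10 | 7-endo-hydroxy-7-exo-[(trimethylsilyl)methyl] adduct of 16 | CC(C)=CCC[C@@]1(C)[C@@](C[Si](C)(C)C)(O)C[C@]2(CC=C(C)C)C(=O)[C@@]1(CC=C(C)C)C(=O)C=C2OC
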